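A Z cannot take up more than 3 E, and the winter flask cannot spend more E than it was given, so we start from those two limits.

| flask | Z | E | temperature | remark | time |
|---|---|---|---|---|---|
| winter | 20 mM | 1.5 equiv | 60 °C | the very flask that is asked about, followed so far |  |
| noon | 20 mM | 1.5 equiv | 45 °C | run made earlier |  |
| flask | 20 mM | 1.50 equiv | 60 °C |  | 1.5 h |

| run | time / min | J / % |
|---|---|---|
| winter | 12.0 | 14.1 |
| winter | 30.0 | 13.1 |
| winter | 60.0 | 12.7 |
| winter | 90.0 | 12.5 |
| noon | 25.0 | 10.6 |
| noon | 60.0 | 6.0 |
| noon | 120 | 6.7 |
| noon | 180 | 5.5 |

(scatter of a reading: 0.5 percentage points)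

- additions bring no volume worth counting
- the numbers in the tables scatter with a standard deviation of 0.5 percentage points
- what may be going on: Z + E -> J + X; E + J -> Q + X; E + Q -> L + X; J <-> G

- J, in percent of the Z first charged, at 1.5 h
- the remedy with the largest gain of J, or "none" below 2 percentage points (oak / elm / birch / ash / none)
- J present, in percent of the Z first charged, after elm
- J present, in percent of the Z first charged, after birch

- oak: at 1.5 h add E, 50.0 % of the amount charged, then wait 25 min
- elm: at 1.5 h take out 90 % of the X then present, then wait 25 min
- birch: change nothing and wait 25 min more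
- ash: at 1.5 h raise the temperature by 15 K, then wait 25 min

*What can the winter flask spend?* Each E step takes one E and gives one X. Its E purse, the [E] charged and so the highest [X] it can reach, is 30.0 mM.

*What would full conversion to L cost?* It would cost 60.0 mM, more than the purse, so E is the limiting reagent in the winter flask. Once the purse of 30.0 mM is spent, J <-> G is the step that can still move.

*Do the readings agree?* J in the winter run drops from 14.1 % to 12.5 %, and its last two readings differ by 0.2 percentage points, less than the scatter of 0.5 points. I commit to their mean, 12.6 %, for now and after birch.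

*Flat could mean slow. What about the noon run?* It has the same purse, 30.0 mM, yet its last reading is 5.5 %. Equal purses with unequal plateaus point to J <-> G, with warmth favouring J, so I choose ash.

*And the others?* Elm removes X, which the scheme lists as a product, so I expect no change. Oak adds 15.0 mM of E, and E + J consumes J, so I expect a loss.

The forecast gives 12.6 % now, 12.5 % after elm, 12.5 % after birch and ash as best, saying of oak that "fresh E would mostly consume J".

The flask gives 13.0 % now, 13.0 % after elm, 13.0 % after birch and ash as best, with a gain of 8.6 points against −3.6 points for oak.

    Z + E → J + X (k = 0.106 M⁻¹ s⁻¹, Ea = 46.0 kJ mol⁻¹)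
    E + J → Q + X (k = 0.234 M⁻¹ s⁻¹, Ea = 45.0 kJ mol⁻¹)
    E + Q → L + X (k = 0.302 M⁻¹ s⁻¹, Ea = 52.0 kJ mol⁻¹)
    J ⇌ G (K = 1.56, k = 0.00487 s⁻¹, Ea = 82.0 kJ mol⁻¹, ΔH = −68.0 kJ mol⁻¹)
    (constants at 60 °C)

In the winter flask, J's half-life by E + J alone, the other concentrations as charged, is 1.6 min, shorter than the 3.6 min of Z by Z + E alone. At 90.0 min the winter flask's purse of 30.0 mM stands as [X] of 30.0 mM, with L at 32.0 % beside Z at 24.3 %. Going up from the winter flask's charge of E, the answer to "now" has moved by 5 points at 2.30 equiv. The neighbour flask with 6.00 equiv of E has a purse of 120 mM, above the demand, which reckons 50.0 % of its E unspent; that neighbour ends with [X] at 60.0 mM and E at 50 % of its charge.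

(Readings and results come from a simulation with constants of no real substance; noise was put on by code.)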